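all flasks: Z 20 mM
- east: D 20 mM; X 24 mM; the very flask that is asked about, followed so far
- flask: D 20.0 mM; X 24.0 mM; time 15 d

east run (percent of the Z charged)

| time / h | Z / % | E / % | J / % |
|---|---|---|---|
| 6.00 | 33.2 | 8.7 | 21.2 |
| 12.0 | 26.3 | 14.4 | 34.3 |
| 20.0 | 24.6 | 22.3 | 41.9 |
| 25.0 | 24.5 | 23.5 | 44.1 |
| 30.0 | 22.7 | 27.4 | 44.1 |
| 40.0 | 23.3 | 26.0 | 44.4 |

(standard deviation of a reading: 1 percentage point)

- in percentages every species weighs as the Z in it: one J counts as two
- the numbers in the tables scatter by 1 percentage point (one standard deviation)
- the reaction counts as stopped when no species that holds the Z changes by six tenths of a point or more over the second half of the time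

1.20 of X per Z charged went into the east flask, yet Z has stood near 23.5% of its charge since 25.0 h. For whoever takes over: over the same readings J averages 44.2%, and Z, E and J together fall 6.7 percentage points short of the charge, which we book to an unseen intermediate. Leave the flask closed and add nothing, for the balance below is written for this charge.

We carry one quantity, Z's share of X: the fraction of the X charge spent on Z, at one X per Z lost.

Z gone = 76.5%

Z's share of X = Z gone × Z charge / X charge = 0.638

The readings show neither reagent, so this is our judgement: we call X the limiting reagent and book the remaining 0.362 of it to D, at one D per X, which leaves D at 56.5% of its charge. If J stays put and the intermediate drains to E, the flask at 15 d holds J at 44.2% and E at 32.3%.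

* at 15 d, what has stopped the reaction, if anything has (D has run out first / X has run out first / all of Z has reacted / it is still moving)
* part of the Z gone at 15 d
* the E standing at 15 d, as a percentage of the Z charged
* the J standing at 15 d, as a percentage of the Z charged

The forecast parts from us on the stop, saying D has run out first since the Z consumed and the J formed together “fits one D per Z plus one more per J”, with Z gone 76.5%, E 28.5% and J 45.5%.

The flask gives: X has run out first, Z gone 76.8%, E 31.0%, J 45.8%.

    Q + G → E (k = 0.150 L mol⁻¹ min⁻¹)
    2 Q → J (k = 0.110 L mol⁻¹ min⁻¹)
    Z + X → Q (k = 0.310 L mol⁻¹ min⁻¹)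
    X + D → G (k = 0.120 L mol⁻¹ min⁻¹)

At the start of this flask the step Z + X → Q uses X 2.6 times as fast as the step X + D → G. With Z's share of X at our 0.638, we had D at 56.5% of its charge, and at 15.0 d the flask holds D at 56.8% with X at 0%. In the neighbour charged with X at 0.300 of the Z charge, the same share puts Z gone at 19.1%, and that flask stands at 21.2%.

Readings and results come from a simulation with made-up constants, noise included.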